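**Plan**

1. The target is read as unit 1 (the styryl-bearing dihydrobenzofuran: O1, C2, C3, benzo ring A) joined through C2 to C7' of unit 2 (the dihydrobenzofuran O1', C2', C3', benzo ring B with the 4'-OH). The nine phenols are carried as methyl ethers and exchanged for acetates before the alkene is made.
2. Retrosynthetic cuts, in order: the acetates; the ring A–vinyl bond (Heck); the C2 epimer; C2–C3 of unit 1 (carbene C–H insertion) and the O1–CH2 ether bond (Mitsunobu); in unit 2 the O1'–C7a' bond together with the C7'–CHO bond in one operation; the C3'–aryl bond (ketone α-arylation); the C2'(=O)–aryl bond (Friedel–Crafts).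
3. Forward: open-chain triarylethanol 7 → furan ring of unit 2 closed by an aryne cascade that also formylates C7' → benzylic alcohol → aryl ether with benzophenone 17 → furan ring of unit 1 by C–H insertion → C2 epimerisation → demethylation/acetylation → Heck → deacetylation.
4. Feature that makes the key event possible: in ring B the oxygen-bearing C7a' and C7' (the carbon that must carry unit 1) are neighbours, and C3a' next to C7a' holds the C3'–C2' chain. A C7a'–F/C7'–Br pair therefore becomes a C7a'≡C7' aryne, to which the C2' alkoxide can add only at C7a' (five-membered ring), leaving the carbanion exactly at C7'.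
5. Stereochemistry: C2'/C3' come from dynamic kinetic resolution in the ketone hydrogenation (catalyst sets C2', Felkin–Anh pairing sets C3') and pass unchanged through the ring closure. C3 comes from the chiral dirhodium carboxylate, C2 from acid equilibration to the trans ring, and the E-alkene from syn-β-hydride elimination in the Heck step.

Key step: step 5

Remark: the sense of induction in step 4 is assigned by analogy with simple aryl alkyl ketones; if a model run shows the opposite sense, the mirror-image catalyst is used and nothing else changes. In step 12 the catalyst enantiomer is chosen by a model run. Compounds 1, 3, 5, 13, 15 and 25 are taken as purchasable.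

**Route**

Step 1
Reactants: 1 2-(2-fluoro-6-methoxyphenyl)acetic acid
Product: 2 2-(3-bromo-2-fluoro-6-methoxyphenyl)acetic acid
Conditions: NBS (1.05 equiv), MeCN, 0 °C to rt
Reagents that add atoms: N-bromosuccinimide, O=C1CCC(=O)N1Br
Why: Electrophilic aromatic bromination; the methoxy group directs para (the position next to fluorine), as in the bromination of 3-fluoroanisole.

Step 2
Reactants: 2 2-(3-bromo-2-fluoro-6-methoxyphenyl)acetic acid; 3 1,3-dimethoxybenzene
Product: 4 2-(3-bromo-2-fluoro-6-methoxyphenyl)-1-(2,4-dimethoxyphenyl)ethan-1-one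
Conditions: (CF3CO)2O (2 equiv), 85% H3PO4 (cat.), 3 (3 equiv), CH2Cl2, rt
Reagents that add atoms: none
Why: Friedel–Crafts acylation through the mixed trifluoroacetic anhydride; 1,3-dimethoxybenzene reacts at C4 and is far more nucleophilic than the bromofluoroanisole ring of 2.

Step 3
Reactants: 4 2-(3-bromo-2-fluoro-6-methoxyphenyl)-1-(2,4-dimethoxyphenyl)ethan-1-one; 5 1-iodo-3,5-dimethoxybenzene
Product: 6 racemic 2-(3-bromo-2-fluoro-6-methoxyphenyl)-1-(2,4-dimethoxyphenyl)-2-(3,5-dimethoxyphenyl)ethan-1-one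
Conditions: Pd2(dba)3 (2 mol %), Xantphos (5 mol %), NaOtBu (1.3 equiv), 5 (1.3 equiv), toluene, 70 °C
Reagents that add atoms: none
Why: Palladium-catalysed α-arylation of a ketone enolate; oxidative addition of zerovalent palladium to the C–I bond of 5 should be much faster than to the electron-rich C–Br bond of 4, and the hindered tertiary product should resist a second arylation.

Step 4
Reactants: 6 racemic 2-(3-bromo-2-fluoro-6-methoxyphenyl)-1-(2,4-dimethoxyphenyl)-2-(3,5-dimethoxyphenyl)ethan-1-one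
Product: 7 (1S,2S)-2-(3-bromo-2-fluoro-6-methoxyphenyl)-1-(2,4-dimethoxyphenyl)-2-(3,5-dimethoxyphenyl)ethan-1-ol
Conditions: RuCl2[(R)-xylbinap][(R)-daipen] (0.5 mol %), t-BuOK (10 mol %), H2 (10 atm), i-PrOH/THF, 30 °C
Reagents that add atoms: none
Why: Noyori hydrogenation with dynamic kinetic resolution: the doubly benzylic α-hydrogen lets t-BuOK racemise C2 through the enolate, while the catalyst adds hydride to one carbonyl face (1S, by analogy with acetophenone) and should reduce faster the enantiomer for which this is also the Felkin–Anh face (bromofluoroanisyl ring as the large group), which sets 2S.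

Step 5
Reactants: 7 (1S,2S)-2-(3-bromo-2-fluoro-6-methoxyphenyl)-1-(2,4-dimethoxyphenyl)-2-(3,5-dimethoxyphenyl)ethan-1-ol
Product: 11 (2S,3S)-2-(2,4-dimethoxyphenyl)-3-(3,5-dimethoxyphenyl)-4-methoxy-2,3-dihydro-1-benzofuran-7-carbaldehyde, via dilithio species 8 (not isolated), via aryne alkoxide 9 (not isolated), via 7-lithiodihydrobenzofuran 10 (not isolated)
Conditions: n-BuLi (1.05 equiv), THF (0.02 M), −78 °C; t-BuLi (2.1 equiv), −78 °C; warm to −30 °C; DMF (5 equiv), −30 to 0 °C; H2O
Reagents that add atoms: N,N-dimethylformamide, CN(C)C=O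
Why: n-BuLi makes the lithium alkoxide and t-BuLi exchanges the bromine (faster at −78 °C than any directed lithiation of the methoxyarenes; the second equivalent destroys t-BuBr) to give 8, which on warming loses LiF across the former C–Li and C–F carbons to give aryne 9. The tethered alkoxide adds to the nearer aryne carbon in a 5-exo-dig closure that forms the O–C(aryl) bond and the dihydrofuran ring, and the aryllithium 10 left on the neighbouring carbon (stabilised by the new ring oxygen) is formylated by DMF. The closest known reaction type is the anionic benzyne cyclisation of a tethered heteroatom nucleophile followed by electrophilic quench of the resulting aryllithium. No stereocenter is formed or touched: the C–O and C–aryl bonds at the two stereocenters of 7 stay intact, so the (1S,2S) alcohol should give the (2S,3S) trans ring. The step needs regiospecific aryne formation (secured by the ortho Br/F pair), attack at the proximal aryne carbon only (the tether on the adjacent ring carbon cannot reach the distal one) and ring closure faster than intermolecular capture (secured by dilution and the absence of other nucleophiles or proton sources).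

Step 6
Reactants: 11 (2S,3S)-2-(2,4-dimethoxyphenyl)-3-(3,5-dimethoxyphenyl)-4-methoxy-2,3-dihydro-1-benzofuran-7-carbaldehyde
Product: 12 [(2S,3S)-2-(2,4-dimethoxyphenyl)-3-(3,5-dimethoxyphenyl)-4-methoxy-2,3-dihydro-1-benzofuran-7-yl]methanol
Conditions: NaBH4, MeOH/THF, 0 °C
Reagents that add atoms: none
Why: Hydride reduction of an aryl aldehyde; the stereocenters are not involved.

Step 7
Reactants: 13 2-bromo-4,6-dimethoxybenzaldehyde
Product: 14 2-bromo-6-hydroxy-4-methoxybenzaldehyde
Conditions: BCl3 (1.2 equiv), CH2Cl2, −78 to 0 °C; H2O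
Reagents that add atoms: none
Why: Chelation-controlled Lewis-acid cleavage of the only methyl ether ortho to the formyl group.

Step 8
Reactants: 14 2-bromo-6-hydroxy-4-methoxybenzaldehyde; 15 (3,5-dimethoxyphenyl)magnesium chloride
Product: 16 racemic 3-bromo-2-[(3,5-dimethoxyphenyl)(hydroxy)methyl]-5-methoxyphenol
Conditions: 15 (2.5 equiv), THF, 0 °C; aqueous work-up
Reagents that add atoms: none
Why: Grignard addition to the aldehyde after the first equivalent is consumed by the phenol; the new stereocenter is racemic and is removed in step 9.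

Step 9
Reactants: 16 racemic 3-bromo-2-[(3,5-dimethoxyphenyl)(hydroxy)methyl]-5-methoxyphenol
Product: 17 (2-bromo-6-hydroxy-4-methoxyphenyl)(3,5-dimethoxyphenyl)methanone
Conditions: MnO2 (activated, excess), CH2Cl2, rt
Reagents that add atoms: none
Why: MnO2 oxidation of a benzhydrylic alcohol to the diaryl ketone; the phenol is left alone.

Step 10
Reactants: 12 [(2S,3S)-2-(2,4-dimethoxyphenyl)-3-(3,5-dimethoxyphenyl)-4-methoxy-2,3-dihydro-1-benzofuran-7-yl]methanol; 17 (2-bromo-6-hydroxy-4-methoxyphenyl)(3,5-dimethoxyphenyl)methanone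
Product: 18 (2-bromo-6-{[(2S,3S)-2-(2,4-dimethoxyphenyl)-3-(3,5-dimethoxyphenyl)-4-methoxy-2,3-dihydro-1-benzofuran-7-yl]methoxy}-4-methoxyphenyl)(3,5-dimethoxyphenyl)methanone
Conditions: PPh3, diisopropyl azodicarboxylate, THF, 0 °C to rt
Reagents that add atoms: none
Why: Mitsunobu etherification of a primary benzylic alcohol with an acidic ortho-acyl phenol; no stereocenter is involved.

Step 11
Reactants: 18 (2-bromo-6-{[(2S,3S)-2-(2,4-dimethoxyphenyl)-3-(3,5-dimethoxyphenyl)-4-methoxy-2,3-dihydro-1-benzofuran-7-yl]methoxy}-4-methoxyphenyl)(3,5-dimethoxyphenyl)methanone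
Product: 19 the hydrazone of 18 (E/Z mixture)
Conditions: N2H4·H2O (20 equiv), AcOH (cat.), n-BuOH, 110 °C
Reagents that add atoms: hydrazine, NN
Why: Condensation of the diaryl ketone with hydrazine, forced by excess reagent and heat because the ketone is di-ortho-substituted; the acid-labile benzylic ether should tolerate catalytic acetic acid.

Step 12
Reactants: 19 the hydrazone of 18
Product: 21 (2R,3S)-4-bromo-2-[(2S,3S)-2-(2,4-dimethoxyphenyl)-3-(3,5-dimethoxyphenyl)-4-methoxy-2,3-dihydro-1-benzofuran-7-yl]-3-(3,5-dimethoxyphenyl)-6-methoxy-2,3-dihydro-1-benzofuran, via diazo compound 20 (not isolated)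
Conditions: MnO2 (8 equiv), CH2Cl2, 0 °C; filter; Rh2(PTAD)4 (1 mol %, enantiomer giving 2R,3S in unit 1), CH2Cl2, 0 °C to rt
Reagents that add atoms: none
Why: Oxidation of the hydrazone to the diaryldiazomethane and dirhodium-catalysed intramolecular 1,5 C–H insertion of the donor/donor carbene into the electron-rich benzylic ether C–H; this reaction type gives cis-2,3-diaryl-2,3-dihydrobenzofurans, and the chiral carboxylate ligands select the carbene face and so should fix C3 as S (C2 is then R).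

Step 13
Reactants: 21 (2R,3S)-4-bromo-2-[(2S,3S)-2-(2,4-dimethoxyphenyl)-3-(3,5-dimethoxyphenyl)-4-methoxy-2,3-dihydro-1-benzofuran-7-yl]-3-(3,5-dimethoxyphenyl)-6-methoxy-2,3-dihydro-1-benzofuran
Product: 22 (2S,3S)-4-bromo-2-[(2S,3S)-2-(2,4-dimethoxyphenyl)-3-(3,5-dimethoxyphenyl)-4-methoxy-2,3-dihydro-1-benzofuran-7-yl]-3-(3,5-dimethoxyphenyl)-6-methoxy-2,3-dihydro-1-benzofuran
Conditions: CF3CO2H (5 equiv), CH2Cl2, 0 °C
Reagents that add atoms: none
Why: Acid-mediated epimerisation: the C2–O1 bond ionises reversibly to a benzylic cation stabilised by the ortho ring oxygen and the para methoxy group of ring B and recloses to the thermodynamically preferred trans ring (C2 becomes S); C3 is not touched and the already trans unit 2 is unchanged.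

Step 14
Reactants: 22 (2S,3S)-4-bromo-2-[(2S,3S)-2-(2,4-dimethoxyphenyl)-3-(3,5-dimethoxyphenyl)-4-methoxy-2,3-dihydro-1-benzofuran-7-yl]-3-(3,5-dimethoxyphenyl)-6-methoxy-2,3-dihydro-1-benzofuran
Product: 24 the octaacetate of the octaphenol corresponding to 22, via octaphenol 23 (not isolated)
Conditions: BBr3 (20 equiv), CH2Cl2, −78 °C to rt; H2O; then Ac2O, pyridine, DMAP (cat.), rt
Reagents that add atoms: acetic anhydride, CC(=O)OC(C)=O
Why: Lewis-acid cleavage of all eight aryl methyl ethers, done before the stilbene exists because acid converts such stilbenes into cyclised products, then acetylation of the crude octaphenol to a stable Heck substrate; any ring opening at C2 or C2' under BBr3 is reversible and should return the trans rings.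

Step 15
Reactants: 24 the octaacetate; 25 4-ethenylphenyl acetate (4-acetoxystyrene)
Product: 26 the nonaacetate of the target
Conditions: 25 (2 equiv), Pd(OAc)2 (5 mol %), P(o-tol)3 (10 mol %), Et3N, DMF, 100 °C
Reagents that add atoms: none
Why: Heck reaction of the aryl bromide; syn-insertion and syn-β-hydride elimination give the E-stilbene, and aryl acetates tolerate the conditions.

Step 16
Reactants: 26 the nonaacetate of the target
Product: 27 CNP0397447.1, the (2S,3S,2'S,3'S) target
Conditions: K2CO3 (cat.), MeOH, 0 °C, argon; then AcOH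
Reagents that add atoms: none
Why: Transesterification of the nine aryl acetates under mild, non-acidic conditions that should leave the stilbene and both trans dihydrofuran rings untouched.

**Compound list**

1 | 2-(2-fluoro-6-methoxyphenyl)acetic acid | COc1cccc(F)c1CC(=O)O | starting material
2 | 2-(3-bromo-2-fluoro-6-methoxyphenyl)acetic acid | COc1ccc(Br)c(F)c1CC(=O)O | intermediate
3 | 1,3-dimethoxybenzene | COc1cccc(OC)c1 | starting material
4 | 2-(3-bromo-2-fluoro-6-methoxyphenyl)-1-(2,4-dimethoxyphenyl)ethan-1-one | COc1ccc(C(=O)Cc2c(OC)ccc(Br)c2F)c(OC)c1 | intermediate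
5 | 1-iodo-3,5-dimethoxybenzene | COc1cc(I)cc(OC)c1 | starting material
6 | racemic 2-(3-bromo-2-fluoro-6-methoxyphenyl)-1-(2,4-dimethoxyphenyl)-2-(3,5-dimethoxyphenyl)ethan-1-one | COc1ccc(C(=O)C(c2cc(OC)cc(OC)c2)c2c(OC)ccc(Br)c2F)c(OC)c1 | intermediate
7 | (1S,2S)-2-(3-bromo-2-fluoro-6-methoxyphenyl)-1-(2,4-dimethoxyphenyl)-2-(3,5-dimethoxyphenyl)ethan-1-ol | O[C@H](c1ccc(OC)cc1OC)[C@H](c1c(OC)ccc(Br)c1F)c1cc(OC)cc(OC)c1 | intermediate
8 | dilithio species: lithium alkoxide of 7 with lithium in place of bromine | [Li]O[C@H](c1ccc(OC)cc1OC)[C@H](c1c(OC)ccc([Li])c1F)c1cc(OC)cc(OC)c1 | intermediate (not isolated)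
9 | aryne alkoxide: lithium (1S,2S)-2-(2,3-didehydro-6-methoxyphenyl)-1-(2,4-dimethoxyphenyl)-2-(3,5-dimethoxyphenyl)ethan-1-olate | [Li]O[C@H](c1ccc(OC)cc1OC)[C@H](C1=C(OC)C=CC#C1)c1cc(OC)cc(OC)c1 | intermediate (not isolated)
10 | [(2S,3S)-2-(2,4-dimethoxyphenyl)-3-(3,5-dimethoxyphenyl)-4-methoxy-2,3-dihydro-1-benzofuran-7-yl]lithium | [Li]c1ccc(OC)c2c1O[C@H](c1ccc(OC)cc1OC)[C@H]2c1cc(OC)cc(OC)c1 | intermediate (not isolated)
11 | (2S,3S)-2-(2,4-dimethoxyphenyl)-3-(3,5-dimethoxyphenyl)-4-methoxy-2,3-dihydro-1-benzofuran-7-carbaldehyde | O=Cc1ccc(OC)c2c1O[C@H](c1ccc(OC)cc1OC)[C@H]2c1cc(OC)cc(OC)c1 | intermediate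
12 | [(2S,3S)-2-(2,4-dimethoxyphenyl)-3-(3,5-dimethoxyphenyl)-4-methoxy-2,3-dihydro-1-benzofuran-7-yl]methanol | OCc1ccc(OC)c2c1O[C@H](c1ccc(OC)cc1OC)[C@H]2c1cc(OC)cc(OC)c1 | intermediate
13 | 2-bromo-4,6-dimethoxybenzaldehyde | COc1cc(Br)c(C=O)c(OC)c1 | starting material
14 | 2-bromo-6-hydroxy-4-methoxybenzaldehyde | COc1cc(O)c(C=O)c(Br)c1 | intermediate
15 | (3,5-dimethoxyphenyl)magnesium chloride | COc1cc([Mg]Cl)cc(OC)c1 | starting material
16 | racemic 3-bromo-2-[(3,5-dimethoxyphenyl)(hydroxy)methyl]-5-methoxyphenol | COc1cc(O)c(C(O)c2cc(OC)cc(OC)c2)c(Br)c1 | intermediate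
17 | (2-bromo-6-hydroxy-4-methoxyphenyl)(3,5-dimethoxyphenyl)methanone | COc1cc(O)c(C(=O)c2cc(OC)cc(OC)c2)c(Br)c1 | intermediate
18 | (2-bromo-6-{[(2S,3S)-2-(2,4-dimethoxyphenyl)-3-(3,5-dimethoxyphenyl)-4-methoxy-2,3-dihydro-1-benzofuran-7-yl]methoxy}-4-methoxyphenyl)(3,5-dimethoxyphenyl)methanone | COc1cc(OCc2ccc(OC)c3c2O[C@H](c2ccc(OC)cc2OC)[C@H]3c2cc(OC)cc(OC)c2)c(C(=O)c2cc(OC)cc(OC)c2)c(Br)c1 | intermediate
19 | hydrazone of 18 | COc1cc(OCc2ccc(OC)c3c2O[C@H](c2ccc(OC)cc2OC)[C@H]3c2cc(OC)cc(OC)c2)c(C(=NN)c2cc(OC)cc(OC)c2)c(Br)c1 | intermediate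
20 | diazo compound from 19 (aryl(3,5-dimethoxyphenyl)diazomethane) | COc1cc(OCc2ccc(OC)c3c2O[C@H](c2ccc(OC)cc2OC)[C@H]3c2cc(OC)cc(OC)c2)c(C(=[N+]=[N-])c2cc(OC)cc(OC)c2)c(Br)c1 | intermediate (not isolated)
21 | (2R,3S)-4-bromo-2-[(2S,3S)-2-(2,4-dimethoxyphenyl)-3-(3,5-dimethoxyphenyl)-4-methoxy-2,3-dihydro-1-benzofuran-7-yl]-3-(3,5-dimethoxyphenyl)-6-methoxy-2,3-dihydro-1-benzofuran (cis in unit 1) | Brc1cc(OC)cc2c1[C@H](c1cc(OC)cc(OC)c1)[C@H](c1ccc(OC)c3c1O[C@H](c1ccc(OC)cc1OC)[C@H]3c1cc(OC)cc(OC)c1)O2 | intermediate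
22 | (2S,3S)-4-bromo-2-[(2S,3S)-2-(2,4-dimethoxyphenyl)-3-(3,5-dimethoxyphenyl)-4-methoxy-2,3-dihydro-1-benzofuran-7-yl]-3-(3,5-dimethoxyphenyl)-6-methoxy-2,3-dihydro-1-benzofuran (trans in both units) | Brc1cc(OC)cc2c1[C@H](c1cc(OC)cc(OC)c1)[C@@H](c1ccc(OC)c3c1O[C@H](c1ccc(OC)cc1OC)[C@H]3c1cc(OC)cc(OC)c1)O2 | intermediate
23 | octaphenol: 22 with all eight methoxy groups as hydroxy groups | Brc1cc(O)cc2c1[C@H](c1cc(O)cc(O)c1)[C@@H](c1ccc(O)c3c1O[C@H](c1ccc(O)cc1O)[C@H]3c1cc(O)cc(O)c1)O2 | intermediate (not isolated)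
24 | octaacetate of 23 | Brc1cc(OC(C)=O)cc2c1[C@H](c1cc(OC(C)=O)cc(OC(C)=O)c1)[C@@H](c1ccc(OC(C)=O)c3c1O[C@H](c1ccc(OC(C)=O)cc1OC(C)=O)[C@H]3c1cc(OC(C)=O)cc(OC(C)=O)c1)O2 | intermediate
25 | 4-ethenylphenyl acetate | CC(=O)Oc1ccc(C=C)cc1 | starting material
26 | nonaacetate of the target | CC(=O)Oc1ccc(/C=C/c2cc(OC(C)=O)cc3c2[C@H](c2cc(OC(C)=O)cc(OC(C)=O)c2)[C@@H](c2ccc(OC(C)=O)c4c2O[C@H](c2ccc(OC(C)=O)cc2OC(C)=O)[C@H]4c2cc(OC(C)=O)cc(OC(C)=O)c2)O3)cc1 | intermediate
27 | CNP0397447.1: 5-[(2S,3S)-2-[(2S,3S)-2-(2,4-dihydroxyphenyl)-3-(3,5-dihydroxyphenyl)-4-hydroxy-2,3-dihydro-1-benzofuran-7-yl]-6-hydroxy-4-[(E)-2-(4-hydroxyphenyl)ethenyl]-2,3-dihydro-1-benzofuran-3-yl]benzene-1,3-diol | Oc1ccc(/C=C/c2cc(O)cc3c2[C@H](c2cc(O)cc(O)c2)[C@@H](c2ccc(O)c4c2O[C@H](c2ccc(O)cc2O)[C@H]4c2cc(O)cc(O)c2)O3)cc1 | target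

**Count and risks**

Total step count: 16. Longest linear sequence: 13 steps (steps 1–6 and 10–16); steps 7–9 make the side fragment 17.

Steps most likely to fail:

Step 4. The hydrogenation may reduce both ketone enantiomers at similar rates, or racemisation may lag behind reduction, so that diastereomers or low enantiomeric purity result; the hindered carbonyl may also react slowly. The fallback sets out from 6 and replaces catalytic resolution by classical resolution. NaBH4 in MeOH (substrate-controlled Felkin–Anh reduction) should give the racemic (1S*,2S*)-2-(3-bromo-2-fluoro-6-methoxyphenyl)-1-(2,4-dimethoxyphenyl)-2-(3,5-dimethoxyphenyl)ethan-1-ol F2. Esterification with (S)-2-methoxy-2-phenylacetic acid (DCC, DMAP) gives the diastereomeric esters (1S,2S)-2-(3-bromo-2-fluoro-6-methoxyphenyl)-1-(2,4-dimethoxyphenyl)-2-(3,5-dimethoxyphenyl)ethyl (S)-2-methoxy-2-phenylacetate F3 and its (1R,2R)-alcohol counterpart F4, which are separated by chromatography or crystallisation. Methanolysis of F3 (K2CO3, MeOH) comes back to the route at 7.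

Step 5. Intermolecular capture of the aryne (by aryllithium or solvent) or slow addition of the hindered lithium alkoxide may compete with the ring closure and lead to oligomers or reduced arene. The fallback sets out from 7 and separates the two events. Bromine–lithium exchange at −100 °C (n-BuLi then t-BuLi, THF/Et2O) and formylation with DMF before the aryllithium can lose LiF should give 3-[(1S,2S)-2-(2,4-dimethoxyphenyl)-1-(3,5-dimethoxyphenyl)-2-hydroxyethyl]-2-fluoro-4-methoxybenzaldehyde F1. In F1 the ortho-formyl group activates the fluoride, so Cs2CO3 in DMF at 60 °C should close the same O–C(aryl) bond by intramolecular addition–elimination through a Meisenheimer adduct, with the stereocenters untouched. This comes back to the route at 11.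

Step 12. The di-ortho-substituted diaryl carbene may dimerise to the azine or insert with poor facial selectivity, and the hindered hydrazone of step 11 may form slowly. The fallback sets out from 12 (with 16 from the side branch) and builds unit 1 by a formal [4+1] annulation instead. Alcohol 12 with tetrahydrothiophene and HBF4·OEt2 in CH2Cl2 gives 1-{[(2S,3S)-2-(2,4-dimethoxyphenyl)-3-(3,5-dimethoxyphenyl)-4-methoxy-2,3-dihydro-1-benzofuran-7-yl]methyl}tetrahydrothiophen-1-ium tetrafluoroborate F5. With Cs2CO3 in MeCN at 60 °C, F5 gives the sulfur ylide and 16 is dehydrated in situ to the ortho-quinone methide; conjugate addition and 5-exo-tet displacement of tetrahydrothiophene should give the trans ring directly. Since this step has no control over C3, 22 is expected together with its diastereomer (2R,3R)-4-bromo-2-[(2S,3S)-2-(2,4-dimethoxyphenyl)-3-(3,5-dimethoxyphenyl)-4-methoxy-2,3-dihydro-1-benzofuran-7-yl]-3-(3,5-dimethoxyphenyl)-6-methoxy-2,3-dihydro-1-benzofuran F6, to be separated by chromatography. This comes back to the route at 22.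

Further compounds
F1 | step 5 | 3-[(1S,2S)-2-(2,4-dimethoxyphenyl)-1-(3,5-dimethoxyphenyl)-2-hydroxyethyl]-2-fluoro-4-methoxybenzaldehyde | O[C@H](c1ccc(OC)cc1OC)[C@H](c1c(OC)ccc(C=O)c1F)c1cc(OC)cc(OC)c1
F2 | step 4 | racemic (1S*,2S*)-2-(3-bromo-2-fluoro-6-methoxyphenyl)-1-(2,4-dimethoxyphenyl)-2-(3,5-dimethoxyphenyl)ethan-1-ol | O[C@H](c1ccc(OC)cc1OC)[C@H](c1c(OC)ccc(Br)c1F)c1cc(OC)cc(OC)c1.O[C@@H](c1ccc(OC)cc1OC)[C@@H](c1c(OC)ccc(Br)c1F)c1cc(OC)cc(OC)c1
F3 | step 4 | (1S,2S)-2-(3-bromo-2-fluoro-6-methoxyphenyl)-1-(2,4-dimethoxyphenyl)-2-(3,5-dimethoxyphenyl)ethyl (S)-2-methoxy-2-phenylacetate | CO[C@H](C(=O)O[C@H](c1ccc(OC)cc1OC)[C@H](c1c(OC)ccc(Br)c1F)c1cc(OC)cc(OC)c1)c1ccccc1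
F4 | step 4 | (1R,2R)-2-(3-bromo-2-fluoro-6-methoxyphenyl)-1-(2,4-dimethoxyphenyl)-2-(3,5-dimethoxyphenyl)ethyl (S)-2-methoxy-2-phenylacetate | CO[C@H](C(=O)O[C@@H](c1ccc(OC)cc1OC)[C@@H](c1c(OC)ccc(Br)c1F)c1cc(OC)cc(OC)c1)c1ccccc1
F5 | step 12 | 1-{[(2S,3S)-2-(2,4-dimethoxyphenyl)-3-(3,5-dimethoxyphenyl)-4-methoxy-2,3-dihydro-1-benzofuran-7-yl]methyl}tetrahydrothiophen-1-ium tetrafluoroborate | F[B-](F)(F)F.C1CC[S+](C1)Cc1ccc(OC)c2c1O[C@H](c1ccc(OC)cc1OC)[C@H]2c1cc(OC)cc(OC)c1
F6 | step 12 | (2R,3R)-4-bromo-2-[(2S,3S)-2-(2,4-dimethoxyphenyl)-3-(3,5-dimethoxyphenyl)-4-methoxy-2,3-dihydro-1-benzofuran-7-yl]-3-(3,5-dimethoxyphenyl)-6-methoxy-2,3-dihydro-1-benzofuran | Brc1cc(OC)cc2c1[C@@H](c1cc(OC)cc(OC)c1)[C@H](c1ccc(OC)c3c1O[C@H](c1ccc(OC)cc1OC)[C@H]3c1cc(OC)cc(OC)c1)O2
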